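**Retrosynthetic overview**
1. Locants follow the asbestinane skeleton: carbocycle C1–C10 bridged by oxygen between C2 and C9 (tetrahydrofuran with C1 and C10), cyclohexane C1/C10–C14, oxepane C1–C2–C3–O–C16–C15–C14.
2. Last ring: the oxonane, closed at C6–C7 by B-alkyl Suzuki–Miyaura coupling on the 2,5-cis tetrahydrofuran; before it C8–C9 (allylsilane on the lactol) and C4–C5 (chelation-controlled vinyl addition).
3. Tetrahydrofuran from the γ-lactone C2–O–C9(=O); C11 oxygen by allylic oxidation and inversion, C12 by hydrogenation.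
4. Key disconnection: C1–C14 together with C10–C11 by an intramolecular Diels–Alder reaction of an acyclic triene, closing cyclohexene and oxepane in one event. What allows it: C1 is the atom shared by cyclohexane, oxepane and tetrahydrofuran; its neighbour C10 carries C9, a carboxyl carbon in the precursor, so C1=C10 can be an alkylidene malonate; and C14 is tied to C2 by the C15–C16–O–C3 ether, a ready five-atom tether.
5. Triene from a Sharpless epoxide (C2, C3) opened at C3 by the C16 alcohol of a dienol that carries the purchased C15 stereocentre; ring order: cyclohexene + oxepane, then lactone/tetrahydrofuran, then oxonane.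

Key step: step 13

Remark: (R)-2-hydroxyoctanoic acid is taken as a purchasable enantiopure acid, and the selenium dioxide oxidation of step 16 is assumed to place the C11 hydroxyl on the convex face (either epimer converges at enone 21).

**Route**

Step 1
Reactants: 1 methyl (R)-3-hydroxy-2-methylpropanoate
Product: 2 methyl (R)-3-[(tert-butyldimethylsilyl)oxy]-2-methylpropanoate
Conditions: t-BuMe2SiCl, imidazole, DMF, rt
Reagents that add atoms: tert-butyl(chloro)dimethylsilane (CC(C)(C)[Si](C)(C)Cl)
Why: Standard silylation of the primary alcohol (later O16); the purchased stereocentre (C15) is not touched.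

Step 2
Reactants: 2 silyl ether ester
Product: 3 (R)-3-[(tert-butyldimethylsilyl)oxy]-2-methylpropanal
Conditions: i-Bu2AlH, CH2Cl2, −78 °C
Reagents that add atoms: none
Why: Half-reduction of the ester through the stable tetrahedral aluminate should give the α-methyl aldehyde (C14) without epimerisation.

Step 3
Reactants: 3 aldehyde
Product: 4 (5S,3E)-6-[(tert-butyldimethylsilyl)oxy]-5-methylhex-3-en-2-one
Conditions: Ph3P=CHC(O)CH3, CH2Cl2, 40 °C
Reagents that add atoms: 1-(triphenylphosphoranylidene)propan-2-one (CC(=O)C=P(c1ccccc1)(c1ccccc1)c1ccccc1)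
Why: Wittig olefination with a stabilised ylide gives the (E)-enone (C13=C14) under neutral conditions that leave C15 intact.

Step 4
Reactants: 4 enone
Product: 5 tert-butyl{[(2S,3E)-2,5-dimethylhexa-3,5-dien-1-yl]oxy}dimethylsilane
Conditions: Ph3PCH3Br, KN(SiMe3)2, THF, −78 → 0 °C
Reagents that add atoms: methyltriphenylphosphonium bromide (C[P+](c1ccccc1)(c1ccccc1)c1ccccc1.[Br-])
Why: Wittig methylenation of the ketone installs C11 and completes the 2-methyl-1,3-diene.

Step 5
Reactants: 5 diene silyl ether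
Product: 6 (2S,3E)-2,5-dimethylhexa-3,5-dien-1-ol
Conditions: Bu4NF, THF, 0 °C → rt
Reagents that add atoms: none
Why: Fluoride desilylation frees the C16 hydroxyl that will become the oxepane oxygen.

Step 6
Reactants: 7 1-[(tert-butyldimethylsilyl)oxy]propan-2-one
Product: 8 methyl (Z)-4-[(tert-butyldimethylsilyl)oxy]-3-methylbut-2-enoate
Conditions: (CF3CH2O)2P(O)CH2CO2Me, KN(SiMe3)2, 18-crown-6, THF, −78 °C
Reagents that add atoms: methyl bis(2,2,2-trifluoroethyl)phosphonoacetate (COC(=O)CP(=O)(OCC(F)(F)F)OCC(F)(F)F)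
Why: Still–Gennari olefination, in which fast elimination from the electron-poor phosphonate adduct should give the (Z)-enoate (C1 and C4 cis).

Step 7
Reactants: 8 (Z)-enoate
Product: 9 (Z)-4-[(tert-butyldimethylsilyl)oxy]-3-methylbut-2-en-1-ol
Conditions: i-Bu2AlH, CH2Cl2, −78 °C
Reagents that add atoms: none
Why: 1,2-Reduction of the enoate gives the (Z)-allylic alcohol with the alkene geometry kept.

Step 8
Reactants: 9 (Z)-allylic alcohol
Product: 10 [(2R,3S)-3-{[(tert-butyldimethylsilyl)oxy]methyl}-3-methyloxiran-2-yl]methanol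
Conditions: Ti(Oi-Pr)4 (cat.), D-(−)-diethyl tartrate (cat.), t-BuOOH, 4 Å MS, CH2Cl2, −20 °C
Reagents that add atoms: tert-butyl hydroperoxide (CC(C)(C)OO)
Why: Sharpless asymmetric epoxidation; the D-(−)-tartrate catalyst delivers oxygen to the alkene face that gives the (2R,3S)-epoxide, which sets C2 and, before inversion, C3.

Step 9
Reactants: 6 dienol; 10 epoxy alcohol
Product: 11 (2R,3R)-4-[(tert-butyldimethylsilyl)oxy]-3-{[(2S,3E)-2,5-dimethylhexa-3,5-dien-1-yl]oxy}-3-methylbutane-1,2-diol
Conditions: BF3·OEt2 (cat.), CH2Cl2, −40 °C, 6 in excess (recovered)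
Reagents that add atoms: none
Why: Lewis-acid-catalysed alcoholysis of a trisubstituted 2,3-epoxy alcohol at its tertiary carbon with inversion should form the tertiary C3–O–C16 ether and set C3, while C2 keeps its configuration.

Step 10
Reactants: 11 diol
Product: 12 1,2-bis(triethylsilyl) ether of 11
Conditions: Et3SiOTf, 2,6-lutidine, CH2Cl2, −78 → 0 °C
Reagents that add atoms: triethylsilyl trifluoromethanesulfonate (CC[Si](CC)(CC)OS(=O)(=O)C(F)(F)F)
Why: Exhaustive silylation with the silyl triflate covers both the primary and the hindered secondary hydroxyl.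

Step 11
Reactants: 12 bis(triethylsilyl) ether
Product: 13 (2S,3R)-4-[(tert-butyldimethylsilyl)oxy]-3-{[(2S,3E)-2,5-dimethylhexa-3,5-dien-1-yl]oxy}-3-methyl-2-[(triethylsilyl)oxy]butanal
Conditions: (COCl)2, DMSO, CH2Cl2, −78 °C; Et3N, −78 → −30 °C
Reagents that add atoms: none
Why: Swern conditions convert a primary triethylsilyl ether directly into the aldehyde (C1), while the secondary triethylsilyl and the primary tert-butyldimethylsilyl ethers should survive.

Step 12
Reactants: 13 aldehyde
Product: 14 triene alkylidene malonate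
Conditions: CH2(CO2CH2CH=CH2)2, piperidine (cat.), AcOH (cat.), 4 Å MS, CH2Cl2, 0 °C → rt
Reagents that add atoms: diallyl malonate (C=CCOC(=O)CC(=O)OCC=C)
Why: Knoevenagel condensation under buffered amine catalysis gives the C1=C10 alkylidene malonate; the low temperature limits epimerisation at C2.

Step 13
Reactants: 14 triene alkylidene malonate
Product: 15 cycloadduct diester
Conditions: toluene (high dilution), BHT (cat.), 100 °C
Reagents that add atoms: none
Why: Thermal normal-demand intramolecular Diels–Alder reaction: the C11=C12–C13=C14 diene adds across the C1=C10 alkylidene malonate in a concerted asynchronous [4+2] event in which C1–C14 (diene terminus to the β-carbon of the malonate) leads and C10–C11 follows. The closest known reaction type is the intramolecular Diels–Alder reaction of 1,3,10-undecatrienes that carry a doubly activated terminal dienophile, which gives 6/7-fused bicycles. The cyclohexene closes as the cycloaddition ring and the oxepane closes as the tether ring, C1–C14 being their shared fusion bond. C1 is controlled by C2 through allylic 1,3-strain (C2–H eclipses the cis ester, the tether carbon C3 lies on the diene face, the silyloxy group on the far face); C14 is controlled by the (E)-diene reacting with the C2 arm exo, which gives the trans ring fusion (H1 and H14 anti); C10 is not stereogenic at this stage. The step needs the trans-fused over the cis-fused adduct: the two identical esters cancel any endo bias, and only the exo-arm transition state keeps the fully substituted C3 with its methyl and silyloxymethyl groups from under the diene. Regiochemistry is fixed by the five-atom tether, which overrides the weak directing effects of the alkyl groups on the diene.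

Step 14
Reactants: 15 cycloadduct diester
Product: 17 lactone allyl ester, via hydroxy diester 16 (not isolated)
Conditions: AcOH/THF/H2O, rt; then PPTS (cat.), toluene, 60 °C
Reagents that add atoms: none
Why: Mild acid cleaves the secondary triethylsilyl ether selectively and the freed C2 hydroxyl closes the five-membered lactone onto the cis ester, which gives the cis C1–C10 ring fusion.

Step 15
Reactants: 17 lactone allyl ester
Product: 19 tricyclic lactone, via lactone acid 18 (not isolated)
Conditions: Pd(PPh3)4 (cat.), morpholine, THF, rt; then toluene, 100 °C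
Reagents that add atoms: none
Why: Palladium-catalysed allyl transfer to morpholine frees the acid and the α-carboxy lactone decarboxylates on heating; protonation of the lactone enol from the convex face should give the cis-fused lactone (H1 and H10 cis).

Step 16
Reactants: 19 tricyclic lactone
Product: 20 C11 allylic alcohol (11-epi)
Conditions: SeO2 (cat.), t-BuOOH, CH2Cl2, rt
Reagents that add atoms: tert-butyl hydroperoxide (CC(C)(C)OO)
Why: Selenium dioxide allylic oxidation (ene reaction, then [2,3]-sigmatropic shift) should attack the ring methylene next to the more substituted alkene carbon, which is C11, with oxygen entering from the convex face.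

Step 17
Reactants: 20 allylic alcohol
Product: 21 enone lactone
Conditions: Dess–Martin periodinane, NaHCO3, CH2Cl2, 0 °C
Reagents that add atoms: none
Why: Buffered Dess–Martin oxidation gives the C11 enone and erases the C11 configuration without touching C12, which is still sp2.

Step 18
Reactants: 21 enone lactone
Product: 22 C11 allylic alcohol (natural configuration)
Conditions: NaBH4, CeCl3·7H2O, MeOH, −78 °C
Reagents that add atoms: none
Why: Luche 1,2-reduction; hydride should attack the convex face, anti to the axial C10–C9 bond, so that O11 ends on the lactone face (H11 cis to H10).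

Step 19
Reactants: 22 allylic alcohol
Product: 23 saturated hydroxy lactone
Conditions: H2 (1 atm), Rh/Al2O3 (cat.), EtOAc, rt
Reagents that add atoms: none
Why: Heterogeneous hydrogenation of the only C=C from the convex face, anti to the lactone and to O11, sets C12 with the methyl cis to O11; C12 is not epimerisable because C11 is an alcohol.

Step 20
Reactants: 23 saturated hydroxy lactone
Product: 24 lactol
Conditions: i-Bu2AlH, CH2Cl2, −78 °C
Reagents that add atoms: none
Why: Low-temperature half-reduction of the γ-lactone stops at the lactol; the free C11 hydroxyl only consumes one more equivalent of hydride.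

Step 21
Reactants: 24 lactol
Product: 25 C9 (2-bromoallyl) tetrahydrofuran
Conditions: CH2=C(Br)CH2SiMe3, BF3·OEt2, CH2Cl2, −78 → −20 °C
Reagents that add atoms: (2-bromoallyl)trimethylsilane (C=C(Br)C[Si](C)(C)C)
Why: Hosomi–Sakurai-type C-allylation of the five-membered oxocarbenium ion on its convex face, anti to the C10–C11 bond, should give the 2,5-cis tetrahydrofuran and set C9.

Step 22
Reactants: 26 (R)-2-hydroxyoctanoic acid
Product: 28 (R)-2-[(tert-butyldiphenylsilyl)oxy]octanoic acid, via silyl ester 27 (not isolated)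
Conditions: t-BuPh2SiCl, imidazole, DMF, rt; then K2CO3 (cat.), MeOH/THF/H2O
Reagents that add atoms: tert-butyl(chloro)diphenylsilane (CC(C)(C)[Si](Cl)(c1ccccc1)c1ccccc1)
Why: Bis-silylation followed by selective hydrolysis of the labile silyl ester leaves the silyl ether of the α-hydroxy acid.

Step 23
Reactants: 25 C9 (2-bromoallyl) tetrahydrofuran; 28 protected acid
Product: 29 C11 ester
Conditions: EDC·HCl, DMAP, CH2Cl2, rt
Reagents that add atoms: none
Why: Steglich esterification of the only free hydroxyl (C11) installs the side chain with both stereocentres unchanged.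

Step 24
Reactants: 29 C11 ester
Product: 30 C4 primary alcohol
Conditions: HF·pyridine, pyridine, THF, 0 °C
Reagents that add atoms: none
Why: Buffered HF·pyridine cleaves the primary tert-butyldimethylsilyl ether and should leave the hindered secondary tert-butyldiphenylsilyl ether.

Step 25
Reactants: 30 C4 primary alcohol
Product: 31 C4 aldehyde
Conditions: Dess–Martin periodinane, NaHCO3, CH2Cl2, rt
Reagents that add atoms: none
Why: Dess–Martin oxidation gives the aldehyde, which cannot enolise because C3 is quaternary.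

Step 26
Reactants: 31 C4 aldehyde
Product: 32 C4 allylic alcohol
Conditions: MgBr2·OEt2, CH2Cl2, −78 °C; then CH2=CHMgBr
Reagents that add atoms: vinylmagnesium bromide (C=C[Mg]Br)
Why: Chelation-controlled (Cram-chelate) addition: magnesium bridges the aldehyde oxygen and the C3 ether oxygen and vinyl attacks from the methyl side, anti to C2, which should give the (4S)-alcohol; the aldehyde reacts well before the hindered ester at −78 °C.

Step 27
Reactants: 32 C4 allylic alcohol
Product: 33 C4 acetate
Conditions: Ac2O, pyridine, DMAP (cat.), CH2Cl2, rt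
Reagents that add atoms: acetic anhydride (CC(=O)OC(C)=O)
Why: Standard acetylation installs the C4 acetate of the target.

Step 28
Reactants: 33 C4 acetate
Product: 35 oxonane macrocycle, via B-alkyl borane 34 (not isolated)
Conditions: 9-BBN, THF, rt; then PdCl2(dppf) (cat.), AsPh3, Cs2CO3, DMF/THF/H2O, 50 °C, high dilution
Reagents that add atoms: none
Why: Anti-Markovnikov hydroboration of the monosubstituted alkene (the bromoalkene is much slower) and intramolecular B-alkyl Suzuki–Miyaura coupling should form C6–C7, closing the nine-membered ring on the 2,5-cis tetrahydrofuran template and leaving the C7 exocyclic methylene.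

Step 29
Reactants: 35 oxonane macrocycle
Product: 36 CNP0132024.3
Conditions: HF·pyridine, THF, rt
Reagents that add atoms: none
Why: Acidic fluoride removes the last silyl ether without acyl migration or loss of the acetate.

**Compound list**

1 | methyl (R)-3-hydroxy-2-methylpropanoate | OC[C@@H](C)C(=O)OC | starting material
2 | methyl (R)-3-[(tert-butyldimethylsilyl)oxy]-2-methylpropanoate | CC(C)(C)[Si](C)(C)OC[C@@H](C)C(=O)OC | intermediate
3 | (R)-3-[(tert-butyldimethylsilyl)oxy]-2-methylpropanal | CC(C)(C)[Si](C)(C)OC[C@@H](C)C=O | intermediate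
4 | (5S,3E)-6-[(tert-butyldimethylsilyl)oxy]-5-methylhex-3-en-2-one | CC(C)(C)[Si](C)(C)OC[C@@H](C)/C=C/C(C)=O | intermediate
5 | tert-butyl{[(2S,3E)-2,5-dimethylhexa-3,5-dien-1-yl]oxy}dimethylsilane | CC(C)(C)[Si](C)(C)OC[C@@H](C)/C=C/C(C)=C | intermediate
6 | (2S,3E)-2,5-dimethylhexa-3,5-dien-1-ol (C11–C17 with the C16 hydroxyl) | OC[C@@H](C)/C=C/C(C)=C | intermediate
7 | 1-[(tert-butyldimethylsilyl)oxy]propan-2-one | CC(=O)CO[Si](C)(C)C(C)(C)C | starting material
8 | methyl (Z)-4-[(tert-butyldimethylsilyl)oxy]-3-methylbut-2-enoate | CC(C)(C)[Si](C)(C)OC/C(C)=C\C(=O)OC | intermediate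
9 | (Z)-4-[(tert-butyldimethylsilyl)oxy]-3-methylbut-2-en-1-ol | CC(C)(C)[Si](C)(C)OC/C(C)=C\CO | intermediate
10 | [(2R,3S)-3-{[(tert-butyldimethylsilyl)oxy]methyl}-3-methyloxiran-2-yl]methanol | CC(C)(C)[Si](C)(C)OC[C@]1(C)O[C@@H]1CO | intermediate
11 | (2R,3R)-4-[(tert-butyldimethylsilyl)oxy]-3-{[(2S,3E)-2,5-dimethylhexa-3,5-dien-1-yl]oxy}-3-methylbutane-1,2-diol (C1–C4 joined through the C3 ether oxygen to C16) | CC(C)(C)[Si](C)(C)OC[C@@](C)(OC[C@@H](C)/C=C/C(C)=C)[C@H](O)CO | intermediate
12 | 1,2-bis(triethylsilyl) ether of diol 11 | CC(C)(C)[Si](C)(C)OC[C@@](C)(OC[C@@H](C)/C=C/C(C)=C)[C@H](O[Si](CC)(CC)CC)CO[Si](CC)(CC)CC | intermediate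
13 | (2S,3R)-4-[(tert-butyldimethylsilyl)oxy]-3-{[(2S,3E)-2,5-dimethylhexa-3,5-dien-1-yl]oxy}-3-methyl-2-[(triethylsilyl)oxy]butanal | CC(C)(C)[Si](C)(C)OC[C@@](C)(OC[C@@H](C)/C=C/C(C)=C)[C@H](O[Si](CC)(CC)CC)C=O | intermediate
14 | diallyl 2-{(2R,3R)-4-[(tert-butyldimethylsilyl)oxy]-3-{[(2S,3E)-2,5-dimethylhexa-3,5-dien-1-yl]oxy}-3-methyl-2-[(triethylsilyl)oxy]butylidene}malonate | CC(C)(C)[Si](C)(C)OC[C@@](C)(OC[C@@H](C)/C=C/C(C)=C)[C@H](O[Si](CC)(CC)CC)C=C(C(=O)OCC=C)C(=O)OCC=C | intermediate
15 | cycloadduct diester: cyclohexene (C1, C10–C14; C12=C13, C12 methyl) trans-fused at C1–C14 to the oxepane (C1–C2–C3–O–C16–C15–C14); two allyl esters on C10; OSiEt3 on C2; CH3 and CH2OSiMe2t-Bu on C3; CH3 on C15; H1 and H14 anti | CC(C)(C)[Si](C)(C)OC[C@@]2(C)OC[C@@H](C)[C@H]3C=C(C)CC(C(=O)OCC=C)(C(=O)OCC=C)[C@@H]3[C@H]2O[Si](CC)(CC)CC | intermediate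
16 | hydroxy diester: 15 with free C2 hydroxyl | CC(C)(C)[Si](C)(C)OC[C@@]2(C)OC[C@@H](C)[C@H]3C=C(C)CC(C(=O)OCC=C)(C(=O)OCC=C)[C@@H]3[C@H]2O | intermediate
17 | lactone allyl ester: γ-lactone O2–C9(=O) cis-fused at C1–C10; the remaining allyl ester on C10 trans to C2 | CC(C)(C)[Si](C)(C)OC[C@@]2(C)OC[C@@H](C)[C@H]3C=C(C)C[C@@]4(C(=O)OCC=C)[C@@H]3[C@H]2OC4=O | intermediate
18 | lactone acid: 17 with CO2H on C10 | CC(C)(C)[Si](C)(C)OC[C@@]2(C)OC[C@@H](C)[C@H]3C=C(C)C[C@@]4(C(=O)O)[C@@H]3[C@H]2OC4=O | intermediate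
19 | tricyclic lactone: cis-fused γ-lactone (H1 and H10 cis), C12=C13 cyclohexene, trans-fused oxepane, CH2OSiMe2t-Bu on C3 | CC(C)(C)[Si](C)(C)OC[C@@]2(C)OC[C@@H](C)[C@H]3C=C(C)C[C@H]4[C@@H]3[C@H]2OC4=O | intermediate
20 | C11 allylic alcohol of 19 with the hydroxyl on the convex face (cis to H10; 11-epi) | CC(C)(C)[Si](C)(C)OC[C@@]2(C)OC[C@@H](C)[C@H]3C=C(C)[C@@H](O)[C@H]4[C@@H]3[C@H]2OC4=O | intermediate
21 | enone lactone: C11 ketone conjugated with C12=C13 | CC(C)(C)[Si](C)(C)OC[C@@]2(C)OC[C@@H](C)[C@H]3C=C(C)C(=O)[C@H]4[C@@H]3[C@H]2OC4=O | intermediate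
22 | C11 allylic alcohol with the hydroxyl on the lactone face (H11 cis to H10; configuration of the target) | CC(C)(C)[Si](C)(C)OC[C@@]2(C)OC[C@@H](C)[C@H]3C=C(C)[C@H](O)[C@H]4[C@@H]3[C@H]2OC4=O | intermediate
23 | saturated hydroxy lactone: C12 methyl cis to O11; H10, H11 and H12 all cis | CC(C)(C)[Si](C)(C)OC[C@@]2(C)OC[C@@H](C)[C@H]3C[C@H](C)[C@H](O)[C@H]4[C@@H]3[C@H]2OC4=O | intermediate
24 | lactol: 23 with C9 as hemiacetal (anomer mixture) | CC(C)(C)[Si](C)(C)OC[C@@]2(C)OC[C@@H](C)[C@H]3C[C@H](C)[C@H](O)[C@H]4[C@@H]3[C@H]2OC4O | intermediate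
25 | C9 (2-bromoallyl) tetrahydrofuran: C8 cis to H10 and cis to C3 across the ring oxygen; free C11 hydroxyl | CC(C)(C)[Si](C)(C)OC[C@@]2(C)OC[C@@H](C)[C@H]3C[C@H](C)[C@H](O)[C@H]4[C@@H]3[C@H]2O[C@@H]4CC(Br)=C | intermediate
26 | (R)-2-hydroxyoctanoic acid | OC(=O)[C@H](O)CCCCCC | starting material
27 | tert-butyldiphenylsilyl (R)-2-[(tert-butyldiphenylsilyl)oxy]octanoate | CC(C)(C)[Si](OC(=O)[C@H](O[Si](c1ccccc1)(c1ccccc1)C(C)(C)C)CCCCCC)(c1ccccc1)c1ccccc1 | intermediate
28 | (R)-2-[(tert-butyldiphenylsilyl)oxy]octanoic acid | OC(=O)[C@H](O[Si](c1ccccc1)(c1ccccc1)C(C)(C)C)CCCCCC | intermediate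
29 | C11 ester of 25 with acid 28 | CC(C)(C)[Si](C)(C)OC[C@@]2(C)OC[C@@H](C)[C@H]3C[C@H](C)[C@H](OC(=O)[C@H](O[Si](c5ccccc5)(c5ccccc5)C(C)(C)C)CCCCCC)[C@H]4[C@@H]3[C@H]2O[C@@H]4CC(Br)=C | intermediate
30 | C4 primary alcohol (CH2OH on C3) | OC[C@@]2(C)OC[C@@H](C)[C@H]3C[C@H](C)[C@H](OC(=O)[C@H](O[Si](c5ccccc5)(c5ccccc5)C(C)(C)C)CCCCCC)[C@H]4[C@@H]3[C@H]2O[C@@H]4CC(Br)=C | intermediate
31 | C4 aldehyde (CHO on C3) | O=C[C@@]2(C)OC[C@@H](C)[C@H]3C[C@H](C)[C@H](OC(=O)[C@H](O[Si](c5ccccc5)(c5ccccc5)C(C)(C)C)CCCCCC)[C@H]4[C@@H]3[C@H]2O[C@@H]4CC(Br)=C | intermediate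
32 | (4S)-allylic alcohol: vinyl (C5=C6) and OH on C4 | C=C[C@H](O)[C@@]2(C)OC[C@@H](C)[C@H]3C[C@H](C)[C@H](OC(=O)[C@H](O[Si](c5ccccc5)(c5ccccc5)C(C)(C)C)CCCCCC)[C@H]4[C@@H]3[C@H]2O[C@@H]4CC(Br)=C | intermediate
33 | C4 acetate of 32 | C=C[C@H](OC(C)=O)[C@@]2(C)OC[C@@H](C)[C@H]3C[C@H](C)[C@H](OC(=O)[C@H](O[Si](c5ccccc5)(c5ccccc5)C(C)(C)C)CCCCCC)[C@H]4[C@@H]3[C@H]2O[C@@H]4CC(Br)=C | intermediate
34 | B-alkyl borane: 9-borabicyclo[3.3.1]nonan-9-yl on C6 | C1CCC2CCCC1B2CC[C@H](OC(C)=O)[C@@]3(C)OC[C@@H](C)[C@H]4C[C@H](C)[C@H](OC(=O)[C@H](O[Si](c5ccccc5)(c5ccccc5)C(C)(C)C)CCCCCC)[C@H]6[C@@H]4[C@H]3O[C@@H]6CC(Br)=C | intermediate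
35 | oxonane macrocycle: silyl ether of the target at the side-chain hydroxyl | C=C1CC[C@H](OC(C)=O)[C@@]2(C)OC[C@@H](C)[C@H]3C[C@H](C)[C@H](OC(=O)[C@H](O[Si](c5ccccc5)(c5ccccc5)C(C)(C)C)CCCCCC)[C@H]4[C@@H]3[C@H]2O[C@@H]4C1 | intermediate
36 | CNP0132024.3: (1R,2R,3R,4S,9R,10S,11S,12S,14R,15S)-asbestinane with C4 acetate, C7 exocyclic methylene and C11 (R)-2-hydroxyoctanoate | C=C1CC[C@H](OC(C)=O)[C@@]2(C)OC[C@@H](C)[C@H]3C[C@H](C)[C@H](OC(=O)[C@H](O)CCCCCC)[C@H]4[C@@H]3[C@H]2O[C@@H]4C1 | target

**Count and risks**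

Total step count: 29. Longest linear sequence: 25 steps (steps 1–5, 9–21, 23–29).

Step 13 is the most likely to fail. The cycloaddition may close the oxepane with the cis instead of the trans ring fusion, or may be slow because the tether ring is seven-membered and the tether works against the electronic preference of the diene. The fallback sets out from aldehyde 13 and changes both dienophile and activation. Wittig reaction with (triphenylphosphoranylidene)acetaldehyde should give the (E)-enal F1. Cyclisation under iminium catalysis with the matched enantiomer of 5-benzyl-2-tert-butyl-3-methylimidazolidin-4-one trifluoroacetate should give the cycloadduct aldehyde F2; here the endo formyl group and the exo C2 arm both point to the trans ring fusion, and the catalyst controls the face. C10 is then epimeric, but aqueous acetic acid removes the triethylsilyl group, the formyl-bearing C10 epimerises through the enol, and the cis-fused lactol F3 should form. Oxidation with PhI(OAc)2 and catalytic TEMPO returns to lactone 19.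

Step 28 is the second risk. The borane may undergo protodeboronation, or the coupling may give open-chain oligomers instead of the strained nine-membered ring. The fallback sets out from acetate 33 and closes the same bond by carbonyl addition. Hydroboration with 9-BBN and oxidation with NaBO3 should give the C6 primary alcohol F4, and Dess–Martin oxidation the C6 aldehyde F5. Nozaki–Hiyama–Kishi cyclisation (CrCl2, catalytic NiCl2, DMSO/THF, high dilution) should give the macrocyclic allylic alcohol F6, a closure of the type known for 2,5-cis tetrahydrofurans carrying these two arms. The C6 hydroxyl is then removed: methyl chloroformate and pyridine give the methyl carbonate F7, and Tsuji reduction (Pd2(dba)3, PBu3, HCO2NH4) should deliver hydride to the more substituted allyl terminus, which keeps the exocyclic methylene and returns to macrocycle 35.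

Step 16 is the third risk. Oxidation may occur at the C12 methyl group or go on to the enone and beyond. The fallback sets out from lactone 19 and brings in O11 through the lactone enolate instead of by C–H oxidation. Deprotonation with LiN(i-Pr)2 and Mukaiyama dehydrogenation with N-tert-butylbenzenesulfinimidoyl chloride should give the C10=C11 unsaturated lactone F8, the diene-conjugated elimination being preferred. Copper-catalysed 1,4-borylation (B2pin2, CuCl, NaOt-Bu, MeOH) from the convex face, with cis reprotonation at C10, should give the C11 boronate F9. Oxidation with NaBO3 with retention returns to alcohol 20.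

**Further compounds**

F1 | step 13 | (E)-enal: 13 extended by CH=CH–CHO at C1 | CC(C)(C)[Si](C)(C)OC[C@@](C)(OC[C@@H](C)/C=C/C(C)=C)[C@H](O[Si](CC)(CC)CC)/C=C/C=O
F2 | step 13 | cycloadduct aldehyde: as 15 but with H and CHO on C10, the CHO trans to C2 | CC(C)(C)[Si](C)(C)OC[C@@]2(C)OC[C@@H](C)[C@H]3C=C(C)C[C@@H](C=O)[C@@H]3[C@H]2O[Si](CC)(CC)CC
F3 | step 13 | cis-fused lactol corresponding to lactone 19 | CC(C)(C)[Si](C)(C)OC[C@@]2(C)OC[C@@H](C)[C@H]3C=C(C)C[C@H]4[C@@H]3[C@H]2OC4O
F4 | step 28 | C6 primary alcohol from hydroboration and oxidation of 33 | OCC[C@H](OC(C)=O)[C@@]2(C)OC[C@@H](C)[C@H]3C[C@H](C)[C@H](OC(=O)[C@H](O[Si](c5ccccc5)(c5ccccc5)C(C)(C)C)CCCCCC)[C@H]4[C@@H]3[C@H]2O[C@@H]4CC(Br)=C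
F5 | step 28 | C6 aldehyde | O=CC[C@H](OC(C)=O)[C@@]2(C)OC[C@@H](C)[C@H]3C[C@H](C)[C@H](OC(=O)[C@H](O[Si](c5ccccc5)(c5ccccc5)C(C)(C)C)CCCCCC)[C@H]4[C@@H]3[C@H]2O[C@@H]4CC(Br)=C
F6 | step 28 | macrocyclic C6 allylic alcohol (C6 epimers) | C=C1C(O)C[C@H](OC(C)=O)[C@@]2(C)OC[C@@H](C)[C@H]3C[C@H](C)[C@H](OC(=O)[C@H](O[Si](c5ccccc5)(c5ccccc5)C(C)(C)C)CCCCCC)[C@H]4[C@@H]3[C@H]2O[C@@H]4C1
F7 | step 28 | C6 methyl carbonate of F6 | C=C1C(OC(=O)OC)C[C@H](OC(C)=O)[C@@]2(C)OC[C@@H](C)[C@H]3C[C@H](C)[C@H](OC(=O)[C@H](O[Si](c5ccccc5)(c5ccccc5)C(C)(C)C)CCCCCC)[C@H]4[C@@H]3[C@H]2O[C@@H]4C1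
F8 | step 16 | C10=C11 unsaturated lactone conjugated with C12=C13 | CC(C)(C)[Si](C)(C)OC[C@@]2(C)OC[C@@H](C)[C@H]3C=C(C)C=C4[C@@H]3[C@H]2OC4=O
F9 | step 16 | C11 pinacol boronate of lactone 19, boron on the convex face | CC(C)(C)[Si](C)(C)OC[C@@]2(C)OC[C@@H](C)[C@H]3C=C(C)[C@@H](B5OC(C)(C)C(C)(C)O5)[C@H]4[C@@H]3[C@H]2OC4=O
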